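**Plan**

- Retrosynthesis: the 5-OH goes back to a peri methyl ether and the C4 ketone to a 4-methoxy group. Ring C is then cut at O1–C2 and C3–C4. Last, the formyl carbon (C4a–C4) and the geranyl chain (C8–C1'') are removed from ring A.
- Enabling feature: ring C (O1, C2, C3, C4, C4a, C8a) shares the C4a–C8a edge with ring A. O1–C8a–C4a–C4 is therefore a salicylaldehyde-derived ortho-quinone methide, and C2–C3 with its phenyl group is styrene.
- Forward: 3,5-dimethoxyphenol is C-geranylated and then formylated. Ring C, the only ring made, closes in one oxa-[4+2] event. Methoxy-to-hydroxy exchange, oxidation and peri-demethylation finish the target.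
- Stereochemistry: C2 (S) comes from the chiral counter-anion of the acid catalyst in the cycloaddition. C4 is transient and is erased by oxidation. The (E)-alkene is carried in from geranyl bromide.

Key step: step 3

Naming note: geranyl = (2E)-3,7-dimethylocta-2,6-dien-1-yl; flavan = 2-phenylchromane, flavanone = 2-phenylchroman-4-one.

Assumption: the sense of induction of the chiral acid cannot be predicted with confidence for this ion pair. It is taken that one of its two enantiomers gives (2S), to be identified in a first test run.

**Route**

Step 1
Reactants: 1 3,5-dimethoxyphenol; 2 geranyl bromide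
Product: 4 2-geranyl-3,5-dimethoxyphenol, via sodium 3,5-dimethoxyphenoxide 3 (not isolated)
Conditions: NaH (1.05 equiv), toluene, 0 °C → rt; then 2 (0.9 equiv), rt
Reagents that add atoms: none
Why: In toluene the sodium phenoxide reacts as a tight ion pair, so the allylic bromide should be displaced (SN2, (E)-alkene retained) by the ortho carbon rather than by oxygen (ortho-selective phenoxide C-alkylation), and the two ortho positions of 1 are equivalent.

Step 2
Reactants: 4 2-geranyl-3,5-dimethoxyphenol
Product: 6 3-geranyl-2-hydroxy-4,6-dimethoxybenzaldehyde, via salicyl alcohol 5 (not isolated)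
Conditions: MgCl2 (anhydrous), Et3N, (CH2O)n, MeCN, reflux; then 1 M HCl, 0 °C
Reagents that add atoms: paraformaldehyde (formaldehyde), C=O
Why: In the Casiraghi–Skattebøl ortho-formylation the magnesium phenoxide delivers formaldehyde only to the free ortho position to give salicyl alcohol 5, which a second formaldehyde oxidises by hydride transfer, so the position between the two methoxy groups should stay untouched.

Step 3
Reactants: 6 3-geranyl-2-hydroxy-4,6-dimethoxybenzaldehyde; 7 trimethyl orthoformate; 8 styrene
Product: 11 (2S,4S)-8-geranyl-4,5,7-trimethoxyflavan, via dimethyl acetal 9 (not isolated), via 4-methoxy ortho-quinone methide 10 (not isolated)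
Conditions: chiral imidodiphosphorimidate Brønsted acid (BINOL-derived, N-triflyl, 3,3'-aryl groups; 5 mol %), 7 (1.5 equiv), 8 (5 equiv), 5 Å molecular sieves, CHCl3, −40 → −20 °C; Et3N quench
Reagents that add atoms: none
Why: Proposed new method: the acid converts aldehyde 6 with orthoformate 7 into acetal 9 and ionises it, with loss of methanol, to the O-protonated form of quinone methide 10, an oxocarbenium ion held in a tight ion pair with the confined chiral anion; the CH2 terminus of styrene 8 then adds to C4 and the benzylic cation developing at C2 is captured by the phenolic oxygen. The closest known reactions are the achiral acid-promoted three-component synthesis of 2,4-cis-4-alkoxyflavans from salicylaldehydes, orthoformates and styrenes, and chiral-acid-catalysed [4+2] cycloadditions of ortho-quinone methides with activated alkenes; using a strong confined acid to engage an unactivated styrene enantioselectively is the new element. Ring C closes as a six-membered ring in an intermolecular, asynchronous inverse-demand oxa-[4+2] (heterodiene O1=C8a–C4a=C4, dienophile C2=C3), which in the stepwise limit is O1 capture of the C2 benzylic cation. C2 (S) is set by the chiral counter-anion, which shields one face of the approaching styrene, while C4 follows from the endo-type arrangement that places phenyl and methoxy cis and equatorial; C4 is cleared later, so only C2 has to be controlled. The regiochemistry (phenyl at C2) is secured by the polarity of styrene, and chemoselectivity against acid-induced closure of the free phenol onto the geranyl C2''=C3'' alkene rests on the much faster ionisation of the acetal, assisted by the two methoxy groups of ring A, at low temperature in a non-polar medium.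

Step 4
Reactants: 11 (2S,4S)-8-geranyl-4,5,7-trimethoxyflavan
Product: 12 (2S)-8-geranyl-5,7-dimethoxyflavan-4-ol (mixture of C4 epimers)
Conditions: PPTS (0.2 equiv), MeCN/H2O 3:1 (0.02 M), rt
Reagents that add atoms: water, O
Why: In this acid-catalysed SN1 solvolysis the C4 benzylic ether, activated by the 5- and 7-methoxy groups and O1 of ring A, should ionise under very mild acid and the cation be trapped by the large excess of water, while C2 is not involved and both C4 epimers serve the next step.

Step 5
Reactants: 12 (2S)-8-geranyl-5,7-dimethoxyflavan-4-ol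
Product: 13 (2S)-8-geranyl-5,7-dimethoxyflavanone
Conditions: Dess–Martin periodinane (1.3 equiv), pyridine, CH2Cl2, 0 °C → rt
Reagents that add atoms: none
Why: Dess–Martin oxidation of a secondary benzylic alcohol runs under buffered, near-neutral conditions that should leave the geranyl alkenes and the C2 stereocentre alone, and it merges both C4 epimers into one ketone.

Step 6
Reactants: 13 (2S)-8-geranyl-5,7-dimethoxyflavanone
Product: 14 (2S)-8-geranyl-5-hydroxy-7-methoxyflavanone (CNP0209584.2)
Conditions: BCl3 (1 M in CH2Cl2, 1.5 equiv), CH2Cl2, −78 → −20 °C; then ice-water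
Reagents that add atoms: none
Why: In this chelation-controlled peri-demethylation BCl3 binds between the C4 carbonyl and the 5-methoxy oxygen and chloride removes that methyl group only, since the 7-methoxy group lacks the chelate, while the low temperature should keep the trisubstituted alkenes and the C2 stereocentre intact.

**Compound list**

1 | 3,5-dimethoxyphenol | COc1cc(O)cc(OC)c1 | starting material
2 | geranyl bromide, (2E)-1-bromo-3,7-dimethylocta-2,6-diene | CC(C)=CCC/C(C)=C/CBr | starting material
3 | sodium 3,5-dimethoxyphenoxide | COc1cc([O-])cc(OC)c1.[Na+] | intermediate (not isolated)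
4 | 2-geranyl-3,5-dimethoxyphenol | COc1cc(O)c(C/C=C(\C)CCC=C(C)C)c(OC)c1 | intermediate
5 | 2-geranyl-6-(hydroxymethyl)-3,5-dimethoxyphenol (salicyl alcohol, formed as its magnesium phenoxide) | COc1cc(OC)c(CO)c(O)c1C/C=C(\C)CCC=C(C)C | intermediate (not isolated)
6 | 3-geranyl-2-hydroxy-4,6-dimethoxybenzaldehyde | COc1cc(OC)c(C=O)c(O)c1C/C=C(\C)CCC=C(C)C | intermediate
7 | trimethyl orthoformate | COC(OC)OC | starting material
8 | styrene | C=Cc1ccccc1 | starting material
9 | 2-(dimethoxymethyl)-6-geranyl-3,5-dimethoxyphenol (dimethyl acetal of 6) | COc1cc(OC)c(C(OC)OC)c(O)c1C/C=C(\C)CCC=C(C)C | intermediate (not isolated)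
10 | 2-geranyl-3,5-dimethoxy-6-(methoxymethylidene)cyclohexa-2,4-dien-1-one (4-methoxy ortho-quinone methide, drawn neutral; it reacts as its O-protonated oxocarbenium form paired with the catalyst anion) | COC=C1C(=O)C(C/C=C(\C)CCC=C(C)C)=C(OC)C=C1OC | intermediate (not isolated)
11 | (2S,4S)-8-geranyl-4,5,7-trimethoxy-2-phenylchromane (2,4-cis-4-methoxyflavan) | COc1cc(OC)c2c(c1C/C=C(\C)CCC=C(C)C)O[C@H](c1ccccc1)C[C@@H]2OC | intermediate
12 | (2S)-8-geranyl-5,7-dimethoxy-2-phenylchroman-4-ol (C4 epimers) | COc1cc(OC)c2c(c1C/C=C(\C)CCC=C(C)C)O[C@H](c1ccccc1)CC2O | intermediate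
13 | (2S)-8-geranyl-5,7-dimethoxy-2-phenylchroman-4-one | COc1cc(OC)c2c(c1C/C=C(\C)CCC=C(C)C)O[C@H](c1ccccc1)CC2=O | intermediate
14 | (2S)-8-geranyl-5-hydroxy-7-methoxy-2-phenylchroman-4-one (CNP0209584.2) | COc1cc(O)c2c(c1C/C=C(\C)CCC=C(C)C)O[C@H](c1ccccc1)CC2=O | target

**Step count and risks**

Total step count: 6. Longest linear sequence: 6 steps (1 → 14).

Steps most likely to fail:

1. Step 3 (proposed new method). Several processes could defeat it:
   - the ion pair may discriminate the styrene faces poorly;
   - a racemic background pathway may compete;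
   - the acid may close the phenol onto the geranyl alkene before the acetal ionises;
   - the oxocarbenium ion may alkylate the electron-rich ring A of a second molecule.

   The fallback uses known chemistry, sets out from 6 and returns at 13. MeMgBr (THF, 0 °C) adds to the aldehyde to give the carbinol 2-geranyl-6-(1-hydroxyethyl)-3,5-dimethoxyphenol F1. MnO2 (CH2Cl2, rt) oxidises it without purification to the acetophenone 1-(3-geranyl-2-hydroxy-4,6-dimethoxyphenyl)ethanone F2. N,N-Dimethylformamide dimethyl acetal (toluene, 90 °C) gives the enaminone (E)-3-(dimethylamino)-1-(3-geranyl-2-hydroxy-4,6-dimethoxyphenyl)prop-2-en-1-one F3. Brief treatment with TsOH in CH2Cl2 closes it, with loss of dimethylamine, to the chromone 8-geranyl-5,7-dimethoxychromone F4. Asymmetric conjugate addition of PhB(OH)2 catalysed by Pd(OCOCF3)2 (divalent palladium) and t-BuPyOx (NH4PF6, H2O, ClCH2CH2Cl, 60 °C; ligand enantiomer chosen for (2S)) should then give flavanone 13 directly, so steps 4 and 5 fall away.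

2. Step 4. The C4 cation may lose a proton to the flav-3-ene, or be attacked by C6 of a second molecule, leading to oligomers. The fallback sets out from 11 and returns at 13 by oxidation instead of solvolysis. DDQ in CH2Cl2/pH 7 buffer at 0 °C should abstract the C4 hydride, which is benzylic and alpha to oxygen. Water adds to the resulting oxocarbenium ion to give the hemiketal (2S)-8-geranyl-4,5,7-trimethoxyflavan-4-ol F5, which loses methanol to ketone 13. This also takes over step 5.

3. Step 1. O-alkylation, attack at the para carbon between the methoxy groups, and double alkylation may erode the yield of the ortho C-geranyl phenol. The fallback sets out from 1 and returns at 4 by directed metalation instead of phenoxide alkylation. MOMCl and i-Pr2NEt (CH2Cl2) give 1,3-dimethoxy-5-(methoxymethoxy)benzene F6. n-BuLi (THF, 0 °C) should lithiate between the OMOM and OMe groups to the aryllithium [2,4-dimethoxy-6-(methoxymethoxy)phenyl]lithium F7. With CuBr·SMe2 (10 mol %) and geranyl bromide 2 this gives 2-geranyl-1,5-dimethoxy-3-(methoxymethoxy)benzene F8. HCl in MeOH at rt removes the MOM group and returns phenol 4.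

Step 6 ranks behind these because chelation-controlled peri-demethylation of 5,7-dimethoxyflavanones with BCl3 is routine, and at −78 °C the geranyl alkenes have no neighbouring free phenol to cyclise onto.

**Further compounds**

F1 | step 3 | 2-geranyl-6-(1-hydroxyethyl)-3,5-dimethoxyphenol | COc1cc(OC)c(C(C)O)c(O)c1C/C=C(\C)CCC=C(C)C
F2 | step 3 | 1-(3-geranyl-2-hydroxy-4,6-dimethoxyphenyl)ethanone | COc1cc(OC)c(C(C)=O)c(O)c1C/C=C(\C)CCC=C(C)C
F3 | step 3 | (E)-3-(dimethylamino)-1-(3-geranyl-2-hydroxy-4,6-dimethoxyphenyl)prop-2-en-1-one | COc1cc(OC)c(C(=O)/C=C/N(C)C)c(O)c1C/C=C(\C)CCC=C(C)C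
F4 | step 3 | 8-geranyl-5,7-dimethoxy-4H-chromen-4-one | COc1cc(OC)c2C(=O)C=COc2c1C/C=C(\C)CCC=C(C)C
F5 | step 4 | (2S)-8-geranyl-4,5,7-trimethoxy-2-phenylchroman-4-ol (hemiketal, not isolated) | COc1cc(OC)c2c(c1C/C=C(\C)CCC=C(C)C)O[C@H](c1ccccc1)CC2(O)OC
F6 | step 1 | 1,3-dimethoxy-5-(methoxymethoxy)benzene | COCOc1cc(OC)cc(OC)c1
F7 | step 1 | [2,4-dimethoxy-6-(methoxymethoxy)phenyl]lithium (not isolated) | [Li]c1c(OC)cc(OC)cc1OCOC
F8 | step 1 | 2-geranyl-1,5-dimethoxy-3-(methoxymethoxy)benzene | COCOc1cc(OC)cc(OC)c1C/C=C(\C)CCC=C(C)C
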